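## Retrosynthetic overview

1. The arene–side-chain bond at C8 is made last, by a catalyst-controlled Friedel–Crafts-type Michael addition of the (2R)-5,7-dihydroxy-6-methylflavanone to an alkylidene-syncarpic acid, as in the presumed biosynthesis. The alkylidene trione comes from isovaleraldehyde and syncarpic acid, itself made by dearomatising tetra-C-methylation of phloroacetophenone.
2. Ring C of the flavanone is closed through its C2–C3 bond: enantioselective 1,6 C–H insertion of a rhodium carbene placed at C3 (from an aryl diazomethyl ketone) into the OCH2Ph group on O1.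
3. Enabling feature: in ring C the stereogenic C2 is a benzylic carbon bound to the ring oxygen O1 and carries ring B. O1–C2–Ph is therefore a benzyl ether in disguise, whose CH2 lies 1,6 to C3 beside the C4 ketone, so an ordinary O-benzyl group ends up as C2 plus ring B.
4. The diazoketone comes from 2-methylphloroglucinol by formylation, a partial benzylation that leaves only the hydroxyl flanked by methyl and carbonyl (capped as acetate), oxidation, and acylation of diazomethane.
5. Ring order: ring A and ring B are bought (ring B as benzyl bromide), ring C is formed in step 6, and the syncarpyl ring (step 8) is attached in step 11.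

Key step: step 6

Assumption: the sense of induction of the two chiral catalysts (steps 6 and 11) is assigned by analogy and would be fixed in a first trial, the mirror-image catalyst being used if it proves opposite; the syncarpyl unit is treated as the enol tautomer drawn in the target structure.

## Route

Step 1
Reactants: 1 2-methylphloroglucinol
Product: 3 2,4,6-trihydroxy-3-methylbenzaldehyde, via aryl iminium chloride 2 (not isolated)
Conditions: POCl3, DMF, EtOAc, 0 °C to rt; then H2O, 50 °C
Reagents that add atoms: N,N-dimethylformamide CN(C)C=O; water O
Why: Vilsmeier–Haack formylation of the electron-rich ring, whose two free positions are equivalent so that only one mono-aldehyde can form, the formyl group then deactivating the ring towards a second attack.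

Step 2
Reactants: 3 2,4,6-trihydroxy-3-methylbenzaldehyde; 4 benzyl bromide (2.1 equiv)
Product: 5 4,6-bis(benzyloxy)-2-hydroxy-3-methylbenzaldehyde
Conditions: K2CO3 (2.2 equiv), DMF, rt
Reagents that add atoms: none
Why: Williamson O-alkylation under weak base should benzylate the para hydroxyl and the less hindered ortho hydroxyl, whereas the hydroxyl flanked by the C-methyl and the formyl group is the most hindered and stays locked in the hydrogen bond to the carbonyl oxygen, the usual outcome of partial alkylation of C-methylated phloroacyl compounds.

Step 3
Reactants: 5 4,6-bis(benzyloxy)-2-hydroxy-3-methylbenzaldehyde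
Product: 6 3,5-bis(benzyloxy)-2-formyl-6-methylphenyl acetate
Conditions: Ac2O, pyridine, DMAP (cat.), CH2Cl2, rt
Reagents that add atoms: acetic anhydride CC(=O)OC(C)=O
Why: DMAP-catalysed acetylation of the remaining chelated phenol turns this oxygen into a non-nucleophilic ester oxygen with no C–H bond in reach of the later carbene, so that it cannot compete in step 6.

Step 4
Reactants: 6 3,5-bis(benzyloxy)-2-formyl-6-methylphenyl acetate
Product: 7 2-acetoxy-4,6-bis(benzyloxy)-3-methylbenzoic acid
Conditions: NaClO2, NaH2PO4, 2-methyl-2-butene (excess), t-BuOH/THF/H2O, 0 °C to rt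
Reagents that add atoms: sodium chlorite [Na+].[O-]Cl=O
Why: Pinnick oxidation converts hindered electron-rich benzaldehydes to the acids under mildly acidic conditions that leave the aryl acetate and the benzyl ethers untouched, the excess alkene removing HOCl before it can chlorinate the free ring position.

Step 5
Reactants: 7 2-acetoxy-4,6-bis(benzyloxy)-3-methylbenzoic acid
Product: 9 3,5-bis(benzyloxy)-2-(diazoacetyl)-6-methylphenyl acetate, via acid chloride 8 (not isolated)
Conditions: (COCl)2, DMF (cat.), CH2Cl2, 0 °C to rt; evaporate; CH2N2 (3 equiv), Et2O/THF, 0 °C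
Reagents that add atoms: diazomethane C=[N+]=[N-]
Why: Acid chloride formation followed by C-acylation of diazomethane (first stage of the Arndt–Eistert sequence), a second equivalent of diazomethane consuming the HCl, in analogy to O-acetylsalicyloyl chloride, whose ortho acetate is inert under these conditions.

Step 6
Reactants: 9 3,5-bis(benzyloxy)-2-(diazoacetyl)-6-methylphenyl acetate
Product: 10 (2R)-7-(benzyloxy)-6-methyl-4-oxo-2-phenyl-3,4-dihydro-2H-chromen-5-yl acetate
Conditions: Rh2(S-PTTL)4 (1 mol%), CH2Cl2, 4 Å MS, 0 °C, slow addition of 9
Reagents that add atoms: none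
Why: The dirhodium tetrakis[N-phthaloyl-(S)-tert-leucinate] expels N2 from 9 to give an electrophilic rhodium carbene at the future C3, which inserts through a concerted, asynchronous, hydride-transfer-like three-centre transition state into a benzylic C–H bond of the ortho O-benzyl group, whose carbon becomes C2 with ring B already attached. The closest known reaction type is the dirhodium-carboxylate-catalysed intramolecular C–H insertion of ortho-alkoxyaryl α-diazoketones next to the ether oxygen, which gives chroman-4-ones. Ring C closes by a 1,6 C–H insertion through a six-membered cyclic transition state; the 1,5 position is the ether oxygen itself, so no five-membered C–H insertion can compete. The only new stereocentre, C2, is set by the chiral tert-leucinate ligands, which select one of the two enantiotopic benzylic hydrogens, the C–H bond being replaced with retention. The step needs chemoselectivity for C–H insertion over oxonium-ylide formation with [1,2]-benzyl shift, and site-selectivity among three oxygen substituents: the inserting C–H is doubly activated (benzylic and α to oxygen), the ylide would have to form at a weakly basic aryl ether oxygen conjugated to the ketone, the acetate has neither a nucleophilic oxygen nor a reachable C–H, and the para benzyl ether is out of reach.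

Step 7
Reactants: 10 (2R)-7-(benzyloxy)-6-methyl-4-oxo-2-phenyl-3,4-dihydro-2H-chromen-5-yl acetate
Product: 12 (2R)-5,7-dihydroxy-6-methyl-2-phenylchroman-4-one, via 5-O-acetyl flavanone 11 (not isolated)
Conditions: H2 (1 atm), 10% Pd/C, EtOAc, rt; filter; then HCl (0.5 M) in MeOH, rt to 40 °C
Reagents that add atoms: none
Why: Hydrogenolysis of the aryl benzyl ether at atmospheric pressure, as practised on benzyloxyflavanones without cleavage of the O1–C2 bond, is followed by acid-catalysed transesterification of the aryl acetate, so that the base-sensitive C2 centre (ring opening to the chalcone) never meets base and should keep its configuration.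

Step 8
Reactants: 13 2',4',6'-trihydroxyacetophenone
Product: 14 6-acetyl-5-hydroxy-2,2,4,4-tetramethylcyclohex-5-ene-1,3-dione (acetylsyncarpic acid)
Conditions: NaOMe (excess), MeI (excess), MeOH, rt to reflux
Reagents that add atoms: iodomethane CI
Why: Exhaustive C-methylation, in which the phloroglucinol ring reacts as its keto-enolate at the two free ring carbons, each taking two methyl groups with loss of aromaticity, while the acetyl-bearing carbon is blocked and the product persists as a stabilised β-triketone enolate.

Step 9
Reactants: 14 acetylsyncarpic acid
Product: 15 2,2,4,4-tetramethylcyclohexane-1,3,5-trione (syncarpic acid)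
Conditions: 6 M HCl (aq), reflux
Reagents that add atoms: none
Why: Acid-mediated retro-Claisen cleavage of the exocyclic acetyl group of the β-triketone, the only unhindered carbonyl open to hydration, releases acetic acid and the cyclic triketone.

Step 10
Reactants: 15 syncarpic acid; 16 isovaleraldehyde (3-methylbutanal)
Product: 18 2,2,4,4-tetramethyl-6-(3-methylbutylidene)cyclohexane-1,3,5-trione, via piperidine Mannich base 17 (not isolated)
Conditions: piperidine (1.1 equiv), CH2Cl2, rt; then 1 M HCl (aq), Et2O, 0 °C; used at once
Reagents that add atoms: none
Why: Knoevenagel condensation routed through the piperidine Mannich base, which stops a second syncarpic acid from adding to the product, acid then protonating the amine and triggering elimination to the alkylidene trione.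

Step 11
Reactants: 12 (2R)-5,7-dihydroxy-6-methyl-2-phenylchroman-4-one; 18 2,2,4,4-tetramethyl-6-(3-methylbutylidene)cyclohexane-1,3,5-trione
Product: 19 (2R)-5,7-dihydroxy-8-[(1S)-1-(2-hydroxy-3,3,5,5-tetramethyl-4,6-dioxocyclohex-1-en-1-yl)-3-methylbutyl]-6-methyl-2-phenyl-2,3-dihydro-4H-chromen-4-one
Conditions: (R)-TRIP [(R)-3,3'-bis(2,4,6-triisopropylphenyl)-1,1'-binaphthyl-2,2'-diyl hydrogen phosphate] (10 mol%), toluene/CH2Cl2, 4 Å MS, −30 °C
Reagents that add atoms: none
Why: Friedel–Crafts-type Michael addition that mirrors the presumed biosynthesis, in which C8, the only free position of ring A and activated by the 7-hydroxyl, adds to the exocyclic β-carbon of the alkylidene trione while the chiral phosphoric acid, hydrogen-bonded to the 7-OH and to a trione carbonyl, exposes one face of the C=C bond and so sets the side-chain centre under catalyst control, the acidic base-free medium and low temperature preserving C2 and suppressing retro-addition and cyclodehydration.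

## Compound list

1 | 2-methylphloroglucinol (2-methylbenzene-1,3,5-triol) | Cc1c(O)cc(O)cc1O | starting material
2 | N-[(2,4,6-trihydroxy-3-methylphenyl)methylidene]-N-methylmethanaminium chloride (aryl iminium chloride) | Cc1c(O)cc(O)c(C=[N+](C)C)c1O.[Cl-] | intermediate
3 | 2,4,6-trihydroxy-3-methylbenzaldehyde | Cc1c(O)cc(O)c(C=O)c1O | intermediate
4 | benzyl bromide | BrCc1ccccc1 | starting material
5 | 4,6-bis(benzyloxy)-2-hydroxy-3-methylbenzaldehyde | Cc1c(O)c(C=O)c(OCc2ccccc2)cc1OCc1ccccc1 | intermediate
6 | 3,5-bis(benzyloxy)-2-formyl-6-methylphenyl acetate | CC(=O)Oc1c(C)c(OCc2ccccc2)cc(OCc2ccccc2)c1C=O | intermediate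
7 | 2-acetoxy-4,6-bis(benzyloxy)-3-methylbenzoic acid | CC(=O)Oc1c(C)c(OCc2ccccc2)cc(OCc2ccccc2)c1C(=O)O | intermediate
8 | 2-acetoxy-4,6-bis(benzyloxy)-3-methylbenzoyl chloride | CC(=O)Oc1c(C)c(OCc2ccccc2)cc(OCc2ccccc2)c1C(=O)Cl | intermediate
9 | 3,5-bis(benzyloxy)-2-(diazoacetyl)-6-methylphenyl acetate | CC(=O)Oc1c(C)c(OCc2ccccc2)cc(OCc2ccccc2)c1C(=O)C=[N+]=[N-] | intermediate
10 | (2R)-7-(benzyloxy)-6-methyl-4-oxo-2-phenyl-3,4-dihydro-2H-chromen-5-yl acetate | Cc1c(OC(C)=O)c2c(cc1OCc1ccccc1)O[C@@H](c1ccccc1)CC2=O | intermediate
11 | (2R)-7-hydroxy-6-methyl-4-oxo-2-phenyl-3,4-dihydro-2H-chromen-5-yl acetate | Cc1c(OC(C)=O)c2c(cc1O)O[C@@H](c1ccccc1)CC2=O | intermediate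
12 | (2R)-5,7-dihydroxy-6-methyl-2-phenylchroman-4-one (2R enantiomer of strobopinin) | Cc1c(O)c2c(cc1O)O[C@@H](c1ccccc1)CC2=O | intermediate
13 | 2',4',6'-trihydroxyacetophenone | CC(=O)c1c(O)cc(O)cc1O | starting material
14 | 6-acetyl-5-hydroxy-2,2,4,4-tetramethylcyclohex-5-ene-1,3-dione (acetylsyncarpic acid) | CC(=O)C1=C(O)C(C)(C)C(=O)C(C)(C)C1=O | intermediate
15 | 2,2,4,4-tetramethylcyclohexane-1,3,5-trione (syncarpic acid) | CC1(C)C(=O)CC(=O)C(C)(C)C1=O | intermediate
16 | isovaleraldehyde (3-methylbutanal) | CC(C)CC=O | starting material
17 | 5-hydroxy-2,2,6,6-tetramethyl-4-[3-methyl-1-(piperidin-1-yl)butyl]cyclohex-4-ene-1,3-dione (racemic Mannich base) | CC(C)CC(N1CCCCC1)C1=C(O)C(C)(C)C(=O)C(C)(C)C1=O | intermediate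
18 | 2,2,4,4-tetramethyl-6-(3-methylbutylidene)cyclohexane-1,3,5-trione | CC(C)CC=C1C(=O)C(C)(C)C(=O)C(C)(C)C1=O | intermediate
19 | (2R)-5,7-dihydroxy-8-[(1S)-1-(2-hydroxy-3,3,5,5-tetramethyl-4,6-dioxocyclohex-1-en-1-yl)-3-methylbutyl]-6-methyl-2-phenyl-2,3-dihydro-4H-chromen-4-one | Cc1c(O)c2c(c([C@H](CC(C)C)C3=C(O)C(C)(C)C(=O)C(C)(C)C3=O)c1O)O[C@@H](c1ccccc1)CC2=O | target

## Step count and risks

Total steps: 11. Longest linear sequence: 8 steps (steps 1–7 and 11, from 2-methylphloroglucinol).

Steps most likely to fail:

Step 6. The carbene may be intercepted by the lone pair of the ortho ether oxygen (oxonium ylide, then [1,2]-benzyl shift to a benzofuranone), and the two enantiotopic benzylic hydrogens may be discriminated incompletely, because one chiral catalyst has to secure chemo- and enantioselectivity at once. The fallback separates the two tasks and replaces asymmetric catalysis by resolution. Setting out from 9, the insertion is run with an achiral catalyst chosen only for C–H insertion selectivity, Rh2(OAc)4 in CH2Cl2 at rt with slow addition, to give racemic 7-(benzyloxy)-6-methyl-4-oxo-2-phenyl-3,4-dihydro-2H-chromen-5-yl acetate F1. F1 is resolved by preparative chromatography on a polysaccharide-carbamate chiral stationary phase; its (2R) enantiomer is 10, where the route is rejoined.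

Step 11. Facial selectivity at the exocyclic alkene carbon rests on catalyst control alone, since C2 is too remote to help, and reversible addition could erode it. The fallback gives up catalyst control and uses the fixed C2 centre to make the problem one of diastereomer separation. Setting out from 12 and 18, the addition is run with an achiral Brønsted acid (diphenyl phosphate, toluene, rt). This should give 19 together with its side-chain epimer (2R)-5,7-dihydroxy-8-[(1R)-1-(2-hydroxy-3,3,5,5-tetramethyl-4,6-dioxocyclohex-1-en-1-yl)-3-methylbutyl]-6-methyl-2-phenyl-2,3-dihydro-4H-chromen-4-one F2. The two are diastereomers and are separated by preparative HPLC on an achiral phase. F2 is returned to the same reversible conditions at higher temperature for re-equilibration and separated again, so the route comes back at 19.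

Step 2. Regiocontrol may be lost in the partial benzylation, through alkylation of the hindered ortho hydroxyl or over-alkylation. The fallback inverts the logic from selective protection to selective deprotection. Setting out from 3, exhaustive benzylation (BnBr in excess, K2CO3, DMF, 60 °C) gives 2,4,6-tris(benzyloxy)-3-methylbenzaldehyde F3. MgBr2·OEt2 (toluene/Et2O, reflux) then removes only a benzyl ether that can chelate the metal together with the formyl oxygen. Of the two ortho ethers, the one squeezed between methyl and formyl is twisted out of conjugation, hence more basic and more strained, and should be cleaved first, which returns the route to 5.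

Further compounds
F1 | step 6 | racemic 7-(benzyloxy)-6-methyl-4-oxo-2-phenyl-3,4-dihydro-2H-chromen-5-yl acetate | Cc1c(OC(C)=O)c2c(cc1OCc1ccccc1)OC(c1ccccc1)CC2=O
F2 | step 11 | (2R)-5,7-dihydroxy-8-[(1R)-1-(2-hydroxy-3,3,5,5-tetramethyl-4,6-dioxocyclohex-1-en-1-yl)-3-methylbutyl]-6-methyl-2-phenyl-2,3-dihydro-4H-chromen-4-one | Cc1c(O)c2c(c([C@@H](CC(C)C)C3=C(O)C(C)(C)C(=O)C(C)(C)C3=O)c1O)O[C@@H](c1ccccc1)CC2=O
F3 | step 2 | 2,4,6-tris(benzyloxy)-3-methylbenzaldehyde | Cc1c(OCc2ccccc2)cc(OCc2ccccc2)c(C=O)c1OCc1ccccc1
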